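Germacrane numbering is used. Everything rests on cutting C3–C4 of the ten-membered carbocycle, because the C3 carbinol and the C4(OH)–C15H2OH glycol together are a masked 2-methylene allylic alcohol. An intramolecular Nozaki–Hiyama–Kishi reaction of the fully decorated seco-aldehyde (C3 aldehyde, C4 2-iodoalkene) closes the ring, sets C3 and leaves C4=C15 for a last dihydroxylation, while α-methylene lactone and angelate stay untouched. The step exploits two rigid turn elements, the Z-C1=C10 olefin and the trans-fused C6–C7 γ-lactone ring, which fold the chain. The precursor is assembled by two stereospecific allylborations that form C8–C9 and C6–C7.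

Key step: step 14

Remark: the locants are C1/C10 = epoxide carbons (C10 bears C14H3), C3 = secondary carbinol, C4 = tertiary carbinol bearing C15H2OH, C6 = lactone carbinol, C7 = ring-fusion CH, C8 = angelate carbinol, C11=C13 = exocyclic methylene and C12 = lactone carbonyl. Compounds 1, 3, 7, 14, 17 and 23 are assumed to be purchasable.

Step 1
Reactants: 1 3-[(tert-butyldiphenylsilyl)oxy]propan-1-ol
Product: 2 3-[(tert-butyldiphenylsilyl)oxy]propyl N,N-diisopropylcarbamate
Conditions: iPr2NC(O)Cl, Et3N, CH2Cl2, reflux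
Reagents that add atoms: N,N-diisopropylcarbamoyl chloride CC(C)N(C(C)C)C(=O)Cl
Why: O-carbamoylation of a primary alcohol installs the directing and leaving group for the lithiation–borylation, and no stereocentre is formed.

Step 2
Reactants: 2 3-[(tert-butyldiphenylsilyl)oxy]propyl N,N-diisopropylcarbamate; 3 isopropenylboronic acid pinacol ester
Product: 6 (R)-tert-butyl{[4-methyl-3-(4,4,5,5-tetramethyl-1,3,2-dioxaborolan-2-yl)pent-4-en-1-yl]oxy}diphenylsilane, via lithiated carbamate 4 (not isolated), via boronate complex 5 (not isolated)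
Conditions: s-BuLi, (−)-sparteine, Et2O, −78 °C; 3, −78 °C; MgBr2·OEt2, −78 °C to reflux
Reagents that add atoms: none
Why: In this lithiation–borylation, sparteine-directed removal of the pro-S proton should give configurationally stable (S)-4, which is borylated with retention to 5 and then undergoes 1,2-migration of the isopropenyl group with inversion and loss of the carbamate, so the boron-bearing carbon (future C1) is set as R.

Step 3
Reactants: 7 3,3-diethoxyprop-1-yne
Product: 9 methyl 4,4-diethoxybut-2-ynoate, via lithium acetylide 8 (not isolated)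
Conditions: n-BuLi, THF, −78 °C; ClCO2Me, −78 to 0 °C
Reagents that add atoms: methyl chloroformate COC(=O)Cl
Why: C-acylation of a lithium acetylide with a chloroformate is routine, and the acetal is inert to the base.

Step 4
Reactants: 9 methyl 4,4-diethoxybut-2-ynoate
Product: 10 methyl 4-oxobut-2-ynoate
Conditions: HCO2H (neat), rt, used at once
Reagents that add atoms: formic acid OC=O
Why: Formolysis of the acetal avoids the aqueous base and nucleophiles that would attack the doubly activated alkyne, and it should release the free ynal.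

Step 5
Reactants: 6 (R)-allylboronate; 10 methyl 4-oxobut-2-ynoate
Product: 12 methyl (4R,6Z)-9-[(tert-butyldiphenylsilyl)oxy]-4-hydroxy-6-methylnon-6-en-2-ynoate, via pinacol borate 11 (not isolated)
Conditions: CH2Cl2, 4 Å MS, −20 °C to rt; aq. NaHCO3 work-up
Reagents that add atoms: none
Why: This is a Type I allylboration through a closed Zimmerman–Traxler chair in which the α-substituent sits axial, away from the pinacol methyls and free of A1,2 strain with the 2-methyl group, so the C–B chirality is transferred to C8 (R) and the trisubstituted C1=C10 olefin should form as the Z isomer in the same event.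

Step 6
Reactants: 12 methyl (4R,6Z)-9-[(tert-butyldiphenylsilyl)oxy]-4-hydroxy-6-methylnon-6-en-2-ynoate
Product: 13 methyl (4R,6Z)-9-[(tert-butyldiphenylsilyl)oxy]-6-methyl-4-[(triethylsilyl)oxy]non-6-en-2-ynoate
Conditions: TESOTf, 2,6-lutidine, CH2Cl2, −78 °C
Reagents that add atoms: triethylsilyl trifluoromethanesulfonate CC[Si](CC)(CC)OS(=O)(=O)C(F)(F)F
Why: Silylation with a silyl triflate and a hindered weak base at low temperature avoids the amine-induced redox isomerisation of the γ-hydroxy ynoate and blocks later butenolide formation.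

Step 7
Reactants: 13 TES-protected ynoate; 14 2-(iodomethyl)-4,4,5,5-tetramethyl-1,3,2-dioxaborolane
Product: 16 methyl (2Z,4R,6Z)-9-[(tert-butyldiphenylsilyl)oxy]-6-methyl-2-[(4,4,5,5-tetramethyl-1,3,2-dioxaborolan-2-yl)methyl]-4-[(triethylsilyl)oxy]nona-2,6-dienoate, via alkenylalane 15 (not isolated)
Conditions: DIBAL-H, HMPA, THF, 0 °C; 14, 0 °C to rt
Reagents that add atoms: none
Why: Conjugate syn-hydroalumination of the ynoate by the DIBAL-H–HMPA complex puts H on C7 and Al on C11, and alkylation of alkenylalane 15 by the iodomethylboronate with retention should give the 2-alkoxycarbonyl allylboronate with C8 cis to the ester (2Z).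

Step 8
Reactants: 17 but-3-yn-1-ol
Product: 18 3-iodobut-3-en-1-ol
Conditions: NaI, TMSCl, H2O, MeCN, rt
Reagents that add atoms: sodium iodide [Na+].[I-]
Why: Markovnikov hydroiodination of a terminal alkyne by HI generated in situ places iodine on the internal carbon (future C4).

Step 9
Reactants: 18 3-iodobut-3-en-1-ol
Product: 19 3-iodobut-3-enal
Conditions: Dess–Martin periodinane, CH2Cl2, 0 °C to rt, used crude
Reagents that add atoms: none
Why: Dess–Martin oxidation is neutral and non-enolising, so the β,γ-unsaturated aldehyde should form without migration of the iodoalkene.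

Step 10
Reactants: 16 (2Z,4R,6Z)-allylboronate; 19 3-iodobut-3-enal
Product: 22 (4R,5R)-4-{(1R,3Z)-6-[(tert-butyldiphenylsilyl)oxy]-1-hydroxy-3-methylhex-3-en-1-yl}-5-(2-iodoprop-2-en-1-yl)-3-methylidenedihydrofuran-2(3H)-one, via borate adduct 20 (not isolated), via TES lactone 21 (not isolated)
Conditions: Sc(OTf)3 (10 mol %), toluene, 0 °C to rt; then p-TsOH·H2O (cat.), MeOH, rt
Reagents that add atoms: none
Why: In this Lewis acid-catalysed Type I allylboration with tandem lactonisation, the chair transition state turns the 2Z geometry into the anti C6/C7 relation (trans-lactone), A1,3 strain with the cis ester holds H-8 in the olefin plane so that the aldehyde should attack anti to the C9 chain with OTES outside (C8 relays to 7S,6R in 21), and the methanolic acid then removes only the labile TES ether.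

Step 11
Reactants: 22 hydroxy lactone; 23 angelic acid [(Z)-2-methylbut-2-enoic acid]
Product: 25 (6R,7R,8R)-C8 angelate of 22, via mixed anhydride 24 (not isolated)
Conditions: 2,4,6-Cl3C6H2COCl, Et3N, toluene, rt; then 22, 80 °C
Reagents that add atoms: none
Why: Yamaguchi-type acylation through the hindered mixed anhydride, run without a nucleophilic catalyst, should esterify the hindered C8 alcohol with retention at C8 and without Z-to-E isomerisation of the angelate.

Step 12
Reactants: 25 C8 angelate silyl ether
Product: 26 (6R,7R,8R)-C3 primary alcohol (side chain (1R,3Z)-1-angeloyloxy-6-hydroxy-3-methylhex-3-en-1-yl)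
Conditions: HF·pyridine, pyridine, THF, 0 °C to rt
Reagents that add atoms: none
Why: Buffered fluoride desilylation is non-basic, so the angelate geometry, the α-methylene lactone and the iodoalkene should survive.

Step 13
Reactants: 26 C3 primary alcohol
Product: 27 (6R,7R,8R)-seco-aldehyde (side chain (1R,3Z)-1-angeloyloxy-3-methyl-6-oxohex-3-en-1-yl)
Conditions: Dess–Martin periodinane, CH2Cl2, 0 °C, used crude
Reagents that add atoms: none
Why: Dess–Martin oxidation under neutral conditions should give the Z-β,γ-unsaturated aldehyde without conjugation of the olefin.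

Step 14
Reactants: 27 seco-aldehyde
Product: 30 (3S,6R,7R,8R,1(10)Z)-8-angeloyloxy-3-hydroxygermacra-1(10),4(15),11(13)-trien-12,6-olide, via alkenylchromium 28 (not isolated), via chromium alkoxide 29 (not isolated)
Conditions: CrCl2 (excess), NiCl2 (cat.), DMSO, rt, slow addition of 27 (final ca. 2 mM); aqueous work-up
Reagents that add atoms: none
Why: Cr(II) reduces Ni(II) to Ni(0), which inserts into the C4–I bond; transmetalation to Cr(III) gives the non-basic alkenylchromium 28, whose C4 adds to the Cr(III)-bound C3 aldehyde to give alkoxide 29, hydrolysed on work-up. This is an intramolecular Nozaki–Hiyama–Kishi reaction of a 2-iodo-1-alkene, a reaction type established for closing nine- to twelve-membered rings that carry an exocyclic methylene carbinol. The ten-membered carbocycle is closed in a 10-exo-trig mode (carbonyl oxygen outside the new ring, C15 left exocyclic), helped by the two turn elements of the chain, the Z-C1=C10 olefin and the trans-fused lactone at C6–C7, and by slow addition at high dilution, which disfavours dimerisation. The one new stereocentre, C3, is under macrocyclic control: the bulky Cr-bound oxygen must point to the ring periphery, and in the folded chain this should expose the Re face of the aldehyde and give 3S, which is the least secure point of the step. The chemoselectivity needed is attack on the aldehyde alone, and it is secured by the low nucleophilicity of organochromium(III) species toward the lactone, the angelate and both conjugated olefins. The neutral medium should also keep the β,γ-unsaturated aldehyde from slipping into conjugation.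

Step 15
Reactants: 30 macrocyclic allylic alcohol
Product: 31 (1R,3S,6R,7S,8R,10S)-8-angeloyloxy-1,10-epoxy-3-hydroxygermacra-4(15),11(13)-dien-12,6-olide
Conditions: D-fructose-derived Shi ketone (30 mol %), Oxone, K2CO3, Bu4NHSO4 (cat.), MeCN–dimethoxymethane/aq. borate–EDTA buffer, 0 °C
Reagents that add atoms: potassium peroxymonosulfate [K+].[O-]S(=O)(=O)OO
Why: In the Shi epoxidation the electrophilic chiral dioxirane should select the only electron-rich trisubstituted olefin (C4=C15 is 1,1-disubstituted and inductively deactivated, C11=C13 and the angelate are electron-poor), and the spiro transition-state mnemonic for this ketone predicts oxygen delivery to the β face, giving the cis (1R,10S)-epoxide.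

Step 16
Reactants: 31 epoxy allylic alcohol
Product: 32 (1R,3S,4R,6R,7S,8R,10S)-8-angeloyloxy-1,10-epoxy-3,4,15-trihydroxygermacr-11(13)-en-12,6-olide (CNP0307250.1)
Conditions: OsO4 (5 mol %), NMO, acetone–H2O, 0 °C
Reagents that add atoms: osmium tetroxide (catalytic oxygen carrier) O=[Os](=O)(=O)=O; N-methylmorpholine N-oxide C[N+]1([O-])CCOCC1; water O
Why: In this Upjohn dihydroxylation OsO4 should pick the remaining non-conjugated olefin and add suprafacially from the α face, anti to the allylic C3 oxygen as the empirical rule for osmylation of allylic alcohols predicts, which sets C4 as R with OH α and CH2OH β while the near-neutral medium spares the epoxide.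

Compound list
1 | 3-[(tert-butyldiphenylsilyl)oxy]propan-1-ol | OCCCO[Si](c1ccccc1)(c1ccccc1)C(C)(C)C | starting material
2 | 3-[(tert-butyldiphenylsilyl)oxy]propyl N,N-diisopropylcarbamate | CC(C)N(C(C)C)C(=O)OCCCO[Si](c1ccccc1)(c1ccccc1)C(C)(C)C | intermediate
3 | isopropenylboronic acid pinacol ester | C=C(C)B1OC(C)(C)C(C)(C)O1 | starting material
4 | (S)-α-lithiated carbamate, (−)-sparteine complex (not isolated) | [Li][C@@H](CCO[Si](c1ccccc1)(c1ccccc1)C(C)(C)C)OC(=O)N(C(C)C)C(C)C | intermediate
5 | lithium (S)-boronate complex (not isolated) | [Li+].C=C(C)[B-]1(OC(C)(C)C(C)(C)O1)[C@@H](CCO[Si](c1ccccc1)(c1ccccc1)C(C)(C)C)OC(=O)N(C(C)C)C(C)C | intermediate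
6 | (R)-tert-butyl{[4-methyl-3-(pinacolboryl)pent-4-en-1-yl]oxy}diphenylsilane | CC1(C)OB(OC1(C)C)[C@H](CCO[Si](c1ccccc1)(c1ccccc1)C(C)(C)C)C(C)=C | intermediate
7 | 3,3-diethoxyprop-1-yne | C#CC(OCC)OCC | starting material
8 | lithium 3,3-diethoxyprop-1-yn-1-ide (not isolated) | [Li]C#CC(OCC)OCC | intermediate
9 | methyl 4,4-diethoxybut-2-ynoate | COC(=O)C#CC(OCC)OCC | intermediate
10 | methyl 4-oxobut-2-ynoate | COC(=O)C#CC=O | intermediate
11 | O-pinacolboryl derivative of 12 (not isolated) | COC(=O)C#C[C@H](OB1OC(C)(C)C(C)(C)O1)C/C(C)=C\CCO[Si](c1ccccc1)(c1ccccc1)C(C)(C)C | intermediate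
12 | methyl (4R,6Z)-9-[(tert-butyldiphenylsilyl)oxy]-4-hydroxy-6-methylnon-6-en-2-ynoate | COC(=O)C#C[C@H](O)C/C(C)=C\CCO[Si](c1ccccc1)(c1ccccc1)C(C)(C)C | intermediate
13 | methyl (4R,6Z)-9-[(tert-butyldiphenylsilyl)oxy]-6-methyl-4-[(triethylsilyl)oxy]non-6-en-2-ynoate | COC(=O)C#C[C@H](O[Si](CC)(CC)CC)C/C(C)=C\CCO[Si](c1ccccc1)(c1ccccc1)C(C)(C)C | intermediate
14 | 2-(iodomethyl)-4,4,5,5-tetramethyl-1,3,2-dioxaborolane | ICB1OC(C)(C)C(C)(C)O1 | starting material
15 | α-(diisobutylalanyl) enoate, Al and H-7 cis, C8 cis to the ester (not isolated) | COC(=O)/C([Al](CC(C)C)CC(C)C)=C\[C@H](O[Si](CC)(CC)CC)C/C(C)=C\CCO[Si](c1ccccc1)(c1ccccc1)C(C)(C)C | intermediate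
16 | methyl (2Z,4R,6Z)-9-[(tert-butyldiphenylsilyl)oxy]-6-methyl-2-[(pinacolboryl)methyl]-4-[(triethylsilyl)oxy]nona-2,6-dienoate | COC(=O)/C(CB1OC(C)(C)C(C)(C)O1)=C\[C@H](O[Si](CC)(CC)CC)C/C(C)=C\CCO[Si](c1ccccc1)(c1ccccc1)C(C)(C)C | intermediate
17 | but-3-yn-1-ol | C#CCCO | starting material
18 | 3-iodobut-3-en-1-ol | C=C(I)CCO | intermediate
19 | 3-iodobut-3-enal | C=C(I)CC=O | intermediate
20 | (6R,7S,8R) open-chain allylboration adduct, methyl 2-methylene ester with C6–OBpin and C8–OTES (not isolated) | COC(=O)C(=C)[C@@H]([C@@H](CC(I)=C)OB1OC(C)(C)C(C)(C)O1)[C@H](O[Si](CC)(CC)CC)C/C(C)=C\CCO[Si](c1ccccc1)(c1ccccc1)C(C)(C)C | intermediate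
21 | (6R,7S,8R) trans-α-methylene-γ-butyrolactone with C8–OTES (not isolated) | C=C1C(=O)O[C@H](CC(I)=C)[C@H]1[C@H](O[Si](CC)(CC)CC)C/C(C)=C\CCO[Si](c1ccccc1)(c1ccccc1)C(C)(C)C | intermediate
22 | (4R,5R)-4-{(1R,3Z)-6-[(tert-butyldiphenylsilyl)oxy]-1-hydroxy-3-methylhex-3-en-1-yl}-5-(2-iodoprop-2-en-1-yl)-3-methylidenedihydrofuran-2(3H)-one | C=C1C(=O)O[C@H](CC(I)=C)[C@H]1[C@H](O)C/C(C)=C\CCO[Si](c1ccccc1)(c1ccccc1)C(C)(C)C | intermediate
23 | angelic acid, (Z)-2-methylbut-2-enoic acid | C/C=C(/C)C(=O)O | starting material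
24 | angelic 2,4,6-trichlorobenzoic anhydride (not isolated) | C/C=C(/C)C(=O)OC(=O)c1c(Cl)cc(Cl)cc1Cl | intermediate
25 | (6R,7R,8R) C8 angelate, C3–OTBDPS | C=C1C(=O)O[C@H](CC(I)=C)[C@H]1[C@H](OC(=O)/C(C)=C\C)C/C(C)=C\CCO[Si](c1ccccc1)(c1ccccc1)C(C)(C)C | intermediate
26 | (6R,7R,8R) C8 angelate, C3 primary alcohol | C=C1C(=O)O[C@H](CC(I)=C)[C@H]1[C@H](OC(=O)/C(C)=C\C)C/C(C)=C\CCO | intermediate
27 | (6R,7R,8R) seco-aldehyde (C3 aldehyde, C4 2-iodoalkene) | C=C1C(=O)O[C@H](CC(I)=C)[C@H]1[C@H](OC(=O)/C(C)=C\C)C/C(C)=C\CC=O | intermediate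
28 | C4 alkenylchromium(III) dichloride of 27 (not isolated) | C=C1C(=O)O[C@H](CC(=C)[Cr](Cl)Cl)[C@H]1[C@H](OC(=O)/C(C)=C\C)C/C(C)=C\CC=O | intermediate
29 | chromium(III) C3 alkoxide of 30 (not isolated) | C=C1C(=O)O[C@@H]2CC(=C)[C@@H](O[Cr](Cl)Cl)C/C=C(/C)C[C@@H](OC(=O)/C(C)=C\C)[C@@H]12 | intermediate
30 | (3S,6R,7R,8R,1(10)Z)-8-angeloyloxy-3-hydroxygermacra-1(10),4(15),11(13)-trien-12,6-olide | C=C1C(=O)O[C@@H]2CC(=C)[C@@H](O)C/C=C(/C)C[C@@H](OC(=O)/C(C)=C\C)[C@@H]12 | intermediate
31 | (1R,3S,6R,7S,8R,10S)-8-angeloyloxy-1,10-epoxy-3-hydroxygermacra-4(15),11(13)-dien-12,6-olide | C=C1C(=O)O[C@@H]2CC(=C)[C@@H](O)C[C@H]3O[C@@]3(C)C[C@@H](OC(=O)/C(C)=C\C)[C@@H]12 | intermediate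
32 | (1R,3S,4R,6R,7S,8R,10S)-8-angeloyloxy-1,10-epoxy-3,4,15-trihydroxygermacr-11(13)-en-12,6-olide (CNP0307250.1) | C=C1C(=O)O[C@@H]2C[C@@](O)(CO)[C@@H](O)C[C@H]3O[C@@]3(C)C[C@@H](OC(=O)/C(C)=C\C)[C@@H]12 | target

Total step count: 16.
Longest linear sequence: 12 steps from 1 (steps 1, 2, 5, 6, 7, 10, 11, 12, 13, 14, 15, 16).

Steps most likely to fail

Step 14. Two things may go wrong: poor facial selectivity in the attack on the C3 aldehyde, because C3 depends only on the fold of the closing chain, and competing oligomerisation. The fallback sets out from 27 and comes back at 30. The ring closure is accepted without stereocontrol. The C3 epimer of the macrocycle F1, alone or mixed with 30, is oxidised with Dess–Martin periodinane to the cross-conjugated macrocyclic enone F2. C3 is then set by reagent control through a Corey–Bakshi–Shibata reduction with (R)-Me-CBS and catecholborane at low temperature, with the 2-substituted alkenyl branch acting as the large group, which should deliver the 3S alcohol 30.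

Step 10. The β,γ-unsaturated iodo aldehyde may isomerise or decompose under the Lewis acid before the slow allylboration of the hindered boronate takes place. The fallback sets out from 16 and comes back at 21.
- The C4–C15 unit is brought in masked as a capped alkyne. 4-(Trimethylsilyl)but-3-ynal F3 is made by Dess–Martin oxidation of commercial 4-(trimethylsilyl)but-3-yn-1-ol.
- F3 is used in the same scandium-catalysed allylboration–lactonisation, stopped before the methanolic acid, to give the silylalkynyl TES lactone F4.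
- Silver(I)-catalysed protodesilylation (AgNO3 cat., aqueous acetone) should give the terminal alkynyl TES lactone F5.
- Syn-iodoboration with B-iodo-9-BBN at −20 °C places iodine on the internal carbon C4 and should give the β-iodoalkenyl-9-BBN lactone F6.
- Protonolysis of F6 with acetic acid should deliver 21, which is carried on to 22 with p-TsOH in methanol as in step 10.

Step 15. The face selectivity may be insufficient if the macrocycle conformation opposes the catalyst, and the allylic C4=C15 olefin may be over-oxidised. The fallback sets out from 30 and comes back at 32, and it changes both the order and the control element. The sterically more accessible exocyclic C4=C15 olefin is osmylated first (OsO4 cat., NMO, low temperature, attack anti to the C3 oxygen) to give the 1(10)-ene triol F7. With no allylic olefin left to compete, the Z-C1=C10 olefin is then epoxidised with VO(acac)2 and t-BuOOH. The β-oriented homoallylic C3 hydroxyl binds vanadium and should deliver oxygen to the β face, which gives 32 directly.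

Further compounds
F1 | step 14 | (3R,6R,7R,8R,1(10)Z)-8-angeloyloxy-3-hydroxygermacra-1(10),4(15),11(13)-trien-12,6-olide (C3 epimer of 30) | C=C1C(=O)O[C@@H]2CC(=C)[C@H](O)C/C=C(/C)C[C@@H](OC(=O)/C(C)=C\C)[C@@H]12
F2 | step 14 | (6R,7R,8R,1(10)Z)-8-angeloyloxy-3-oxogermacra-1(10),4(15),11(13)-trien-12,6-olide | C=C1C(=O)O[C@@H]2CC(=C)C(=O)C/C=C(/C)C[C@@H](OC(=O)/C(C)=C\C)[C@@H]12
F3 | step 10 | 4-(trimethylsilyl)but-3-ynal | C[Si](C)(C)C#CCC=O
F4 | step 10 | analogue of 21 with a 3-(trimethylsilyl)prop-2-yn-1-yl group at C6 | C=C1C(=O)O[C@H](CC#C[Si](C)(C)C)[C@H]1[C@H](O[Si](CC)(CC)CC)C/C(C)=C\CCO[Si](c1ccccc1)(c1ccccc1)C(C)(C)C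
F5 | step 10 | analogue of 21 with a prop-2-yn-1-yl group at C6 | C=C1C(=O)O[C@H](CC#C)[C@H]1[C@H](O[Si](CC)(CC)CC)C/C(C)=C\CCO[Si](c1ccccc1)(c1ccccc1)C(C)(C)C
F6 | step 10 | analogue of 21 with a 3-(9-borabicyclo[3.3.1]nonan-9-yl)-2-iodoprop-2-en-1-yl group at C6, I and B cis | C=C1C(=O)O[C@H](C/C(I)=C/B2C3CCCC2CCC3)[C@H]1[C@H](O[Si](CC)(CC)CC)C/C(C)=C\CCO[Si](c1ccccc1)(c1ccccc1)C(C)(C)C
F7 | step 15 | (3S,4R,6R,7R,8R,1(10)Z)-8-angeloyloxy-3,4,15-trihydroxygermacra-1(10),11(13)-dien-12,6-olide | C=C1C(=O)O[C@@H]2C[C@@](O)(CO)[C@@H](O)C/C=C(/C)C[C@@H](OC(=O)/C(C)=C\C)[C@@H]12
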